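The bicyclo[3.2.1]oct-3-ene-2,8-dione is traced to a quinone and a stilbene. A TADDOL–titanium-controlled [2+2] addition of tetra-O-benzylpiceatannol to 2-methoxy-6-methyl-1,4-benzoquinone gives a cyclobutane-fused enedione. In the key step TiCl4 ionises the benzylic cyclobutane bond C4–C7 (target numbering) and the cation recloses on the enol ether carbon C1: the four-membered ring C4–C5–C6–C7 grows into the cyclopentanone C1–C8–C5–C6–C7, and the bridged core with all four stereocentres is in place. The step exploits the para-oxygenated aryl on C7, which carries the cation, and the 1,3-placement of C1 and C5 across the C8 carbonyl. Triflate reduction at C3 and a vinylogous aldol condensation at the C4 methyl finish.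

Key step: step 4

Remark: atom numbers in the text are those of the target skeleton, bicyclo[3.2.1]octane C1–C8 (C1, C5 bridgeheads; C2, C8 carbonyls; C4 styryl-bearing; C6 carries the 3,5-dioxygenated aryl, C7 the 3,4-dioxygenated aryl).
Remark: the facial sense of the (4S,5S)-TADDOLate promoter in step 3 is assigned by analogy with simpler styrenes; should it deliver the mirror-image cyclobutane, the (4R,5R)-diol is used instead.

Step 1
Reactants: 1 2-methoxy-6-methylphenol
Product: 2 2-methoxy-6-methylcyclohexa-2,5-diene-1,4-dione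
Conditions: O2 (1 atm), Co(salen) (5 mol %), DMF, 25 °C
Reagents that add atoms: dioxygen, O=O
Why: Cobalt–salen-catalysed aerobic oxidation of a 2,6-disubstituted phenol should give the para-quinone, the free para position being the only site open to oxygenation.

Step 2
Reactants: 3 piceatannol, (E)-4-[2-(3,5-dihydroxyphenyl)ethenyl]benzene-1,2-diol
Product: 4 (E)-1,2-bis(benzyloxy)-4-{2-[3,5-bis(benzyloxy)phenyl]ethenyl}benzene
Conditions: BnBr, K2CO3, DMF, 60 °C
Reagents that add atoms: benzyl bromide, BrCc1ccccc1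
Why: Williamson etherification of the four phenols should proceed cleanly, and the benzyl ethers keep the 3,4-dioxygenated ring electron-rich while being inert to the titanium, triflation and palladium steps that follow.

Step 3
Reactants: 2 2-methoxy-6-methylcyclohexa-2,5-diene-1,4-dione; 4 (E)-1,2-bis(benzyloxy)-4-{2-[3,5-bis(benzyloxy)phenyl]ethenyl}benzene
Product: 5 (1R,6S,7S,8R)-8-[3,4-bis(benzyloxy)phenyl]-7-[3,5-bis(benzyloxy)phenyl]-3-methoxy-1-methylbicyclo[4.2.0]oct-3-ene-2,5-dione
Conditions: TiCl2[(4S,5S)-TADDOLate] (3 equiv, made in the flask from TiCl4, Ti(OiPr)4 and (4S,5S)-TADDOL), CH2Cl2, −78 °C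
Reagents that add atoms: none
Why: This is the Lewis-acid-promoted stepwise formal [2+2] cycloaddition of a 2-alkoxy-1,4-benzoquinone with an electron-rich styrene-type alkene: titanium chelates the C3 carbonyl and the C2 methoxy oxygen, the alkene carbon remote from the 3,4-dioxygenated ring (future C6) attacks C5, the para-benzyloxybenzyl cation closes on the enolate carbon C4, the chiral TADDOLate shields one quinone face so that C5 and C6 are set in the first bond formation, ring fusion is necessarily cis and the aryl groups stay trans as in the E-alkene.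

Step 4
Reactants: 5 (1R,6S,7S,8R)-8-[3,4-bis(benzyloxy)phenyl]-7-[3,5-bis(benzyloxy)phenyl]-3-methoxy-1-methylbicyclo[4.2.0]oct-3-ene-2,5-dione
Product: 8 (1S,5S,6S,7S)-7-[3,4-bis(benzyloxy)phenyl]-6-[3,5-bis(benzyloxy)phenyl]-3-hydroxy-4-methylbicyclo[3.2.1]oct-3-ene-2,8-dione, via benzylic cation–dienolate zwitterion 6 (not isolated), via bridged O-methyloxocarbenium enolate 7 (not isolated)
Conditions: TiCl4 (3 equiv), CH2Cl2, −78 °C; aq. NaHCO3 quench at −78 °C
Reagents that add atoms: none
Why: TiCl4 chelates the C3 carbonyl and the C2 methoxy oxygen and heterolyses the strained cyclobutane bond C4–C7 to a tetravalent-titanium dienolate (O–C3=C4) and a C7 benzylic cation stabilised by the para-benzyloxy group (6). The cation is captured by C1, the nucleophilic β-carbon of the methyl enol ether, in a 5-(enolexo)-exo-trig closure that turns the cyclobutane C4–C5–C6–C7 into the cyclopentanone ring C1–C8–C5–C6–C7 and bridges the six-membered ring (7); chloride then removes the oxocarbenium methyl group as chloromethane, which makes the ring expansion irreversible, and work-up frees the C3 enol. The closest known reaction type is the Lewis-acid-induced rearrangement of 8-aryl-3-methoxybicyclo[4.2.0]oct-3-ene-2,5-diones to 7-aryl-3-hydroxybicyclo[3.2.1]oct-3-ene-2,8-diones, a cyclobutane-to-cyclopentane enlargement by net shift of the benzylic carbon. C5 and C6 are not touched and keep the configuration and enantiomeric purity set in step 3; C1 is fixed by the tether, since the cation held on C6 can reach only the face of C1 syn to C6; C7 is set by closure through the conformer of the planar cation that keeps its aryl group anti to the C6 aryl group, which places it endo over the C2–C4 bridge and trans to its neighbour. The step needs carbon capture at C1 in preference to return to C4 and to proton loss at C5 followed by oxygen capture (aromatisation to a dihydrobenzofuranol); the high nucleophilicity of the enol ether carbon, the irreversible dealkylation and aprotic conditions at −78 °C should secure it.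

Step 5
Reactants: 8 (1S,5S,6S,7S)-7-[3,4-bis(benzyloxy)phenyl]-6-[3,5-bis(benzyloxy)phenyl]-3-hydroxy-4-methylbicyclo[3.2.1]oct-3-ene-2,8-dione
Product: 9 (1S,5S,6S,7S)-7-[3,4-bis(benzyloxy)phenyl]-6-[3,5-bis(benzyloxy)phenyl]-4-methyl-2,8-dioxobicyclo[3.2.1]oct-3-en-3-yl trifluoromethanesulfonate
Conditions: Tf2O, pyridine, CH2Cl2, −78 → 0 °C
Reagents that add atoms: trifluoromethanesulfonic anhydride, O=S(=O)(OS(=O)(=O)C(F)(F)F)C(F)(F)F
Why: O-sulfonylation of the acidic diosphenol (the enol of the 1,2-dione) should give the vinyl triflate at the only hydroxyl group without touching a stereocentre.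

Step 6
Reactants: 9 (1S,5S,6S,7S)-7-[3,4-bis(benzyloxy)phenyl]-6-[3,5-bis(benzyloxy)phenyl]-4-methyl-2,8-dioxobicyclo[3.2.1]oct-3-en-3-yl trifluoromethanesulfonate
Product: 10 (1R,5S,6S,7S)-7-[3,4-bis(benzyloxy)phenyl]-6-[3,5-bis(benzyloxy)phenyl]-4-methylbicyclo[3.2.1]oct-3-ene-2,8-dione
Conditions: Pd(OAc)2 (5 mol %), PPh3, HCO2H, Et3N, DMF, 60 °C
Reagents that add atoms: none
Why: Palladium-catalysed formate reduction of a vinyl triflate (oxidative addition to zerovalent palladium, formate exchange, decarboxylation to the hydride, reductive elimination) should replace the C3 oxygen by hydrogen while ketones, benzyl ethers and stereocentres stay untouched.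

Step 7
Reactants: 10 (1R,5S,6S,7S)-7-[3,4-bis(benzyloxy)phenyl]-6-[3,5-bis(benzyloxy)phenyl]-4-methylbicyclo[3.2.1]oct-3-ene-2,8-dione; 11 3,4-bis(benzyloxy)benzaldehyde
Product: 12 (1R,5S,6S,7S)-7-[3,4-bis(benzyloxy)phenyl]-6-[3,5-bis(benzyloxy)phenyl]-4-{(E)-2-[3,4-bis(benzyloxy)phenyl]ethenyl}bicyclo[3.2.1]oct-3-ene-2,8-dione
Conditions: pyrrolidine (30 mol %), AcOH (30 mol %), toluene, 4 Å MS, 60 °C
Reagents that add atoms: none
Why: Amine-catalysed vinylogous aldol condensation through the cross-conjugated dienamine of the β-methyl enone should occur only at the C4 methyl group, because the other α′ and γ positions are bridgeheads, and dehydration gives the conjugated E-styryl dienone without hydroxide or alkoxide that could open the bridgehead 1,3-diketone.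

Step 8
Reactants: 12 (1R,5S,6S,7S)-7-[3,4-bis(benzyloxy)phenyl]-6-[3,5-bis(benzyloxy)phenyl]-4-{(E)-2-[3,4-bis(benzyloxy)phenyl]ethenyl}bicyclo[3.2.1]oct-3-ene-2,8-dione
Product: 13 (1R,5S,6S,7S)-7-(3,4-dihydroxyphenyl)-6-(3,5-dihydroxyphenyl)-4-[(E)-2-(3,4-dihydroxyphenyl)ethenyl]bicyclo[3.2.1]oct-3-ene-2,8-dione (CNP0285027.2)
Conditions: BCl3, C6HMe5, CH2Cl2, −78 °C; MeOH quench at −78 °C
Reagents that add atoms: none
Why: Lewis-acid debenzylation in the presence of pentamethylbenzene as benzyl-cation scavenger should cleave the six aryl benzyl ethers at −78 °C without reducing the alkenes, and the low temperature limits acid-induced opening of the C1–C7 bond.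

Compound list
1 | 2-methoxy-6-methylphenol | COc1cccc(C)c1O | starting material
2 | 2-methoxy-6-methylcyclohexa-2,5-diene-1,4-dione | COC1=CC(=O)C=C(C)C1=O | intermediate
3 | piceatannol, (E)-4-[2-(3,5-dihydroxyphenyl)ethenyl]benzene-1,2-diol | Oc1ccc(/C=C/c2cc(O)cc(O)c2)cc1O | starting material
4 | (E)-1,2-bis(benzyloxy)-4-{2-[3,5-bis(benzyloxy)phenyl]ethenyl}benzene | C(Oc1ccc(/C=C/c2cc(OCc3ccccc3)cc(OCc3ccccc3)c2)cc1OCc1ccccc1)c1ccccc1 | intermediate
5 | (1R,6S,7S,8R)-8-[3,4-bis(benzyloxy)phenyl]-7-[3,5-bis(benzyloxy)phenyl]-3-methoxy-1-methylbicyclo[4.2.0]oct-3-ene-2,5-dione (cis-fused, aryl groups trans) | COC1=CC(=O)[C@H]2[C@@H](c3cc(OCc4ccccc4)cc(OCc4ccccc4)c3)[C@H](c3ccc(OCc4ccccc4)c(OCc4ccccc4)c3)[C@@]2(C)C1=O | intermediate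
6 | benzylic cation–dienolate zwitterion from cleavage of the C4–C7 bond of 5 (titanium-bound in the flask, drawn metal-free) | COC1=CC(=O)[C@@H]([C@@H](c2cc(OCc3ccccc3)cc(OCc3ccccc3)c2)[CH+]c2ccc(OCc3ccccc3)c(OCc3ccccc3)c2)C(C)=C1[O-] | intermediate
7 | bridged O-methyloxocarbenium enolate, the 2-O-methyl cation of the enolate of 8 (titanium-bound in the flask, drawn metal-free) | C[O+]=C1C([O-])=C(C)[C@H]2C(=O)[C@@H]1[C@@H](c1ccc(OCc3ccccc3)c(OCc3ccccc3)c1)[C@@H]2c1cc(OCc3ccccc3)cc(OCc3ccccc3)c1 | intermediate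
8 | (1S,5S,6S,7S)-7-[3,4-bis(benzyloxy)phenyl]-6-[3,5-bis(benzyloxy)phenyl]-3-hydroxy-4-methylbicyclo[3.2.1]oct-3-ene-2,8-dione | O=C1C(O)=C(C)[C@H]2C(=O)[C@@H]1[C@@H](c1ccc(OCc3ccccc3)c(OCc3ccccc3)c1)[C@@H]2c1cc(OCc3ccccc3)cc(OCc3ccccc3)c1 | intermediate
9 | (1S,5S,6S,7S)-7-[3,4-bis(benzyloxy)phenyl]-6-[3,5-bis(benzyloxy)phenyl]-4-methyl-2,8-dioxobicyclo[3.2.1]oct-3-en-3-yl trifluoromethanesulfonate | O=C1C(OS(=O)(=O)C(F)(F)F)=C(C)[C@H]2C(=O)[C@@H]1[C@@H](c1ccc(OCc3ccccc3)c(OCc3ccccc3)c1)[C@@H]2c1cc(OCc3ccccc3)cc(OCc3ccccc3)c1 | intermediate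
10 | (1R,5S,6S,7S)-7-[3,4-bis(benzyloxy)phenyl]-6-[3,5-bis(benzyloxy)phenyl]-4-methylbicyclo[3.2.1]oct-3-ene-2,8-dione | O=C1C=C(C)[C@H]2C(=O)[C@@H]1[C@@H](c1ccc(OCc3ccccc3)c(OCc3ccccc3)c1)[C@@H]2c1cc(OCc3ccccc3)cc(OCc3ccccc3)c1 | intermediate
11 | 3,4-bis(benzyloxy)benzaldehyde | O=Cc1ccc(OCc2ccccc2)c(OCc2ccccc2)c1 | starting material
12 | (1R,5S,6S,7S)-7-[3,4-bis(benzyloxy)phenyl]-6-[3,5-bis(benzyloxy)phenyl]-4-{(E)-2-[3,4-bis(benzyloxy)phenyl]ethenyl}bicyclo[3.2.1]oct-3-ene-2,8-dione | O=C1C=C(/C=C/c2ccc(OCc3ccccc3)c(OCc3ccccc3)c2)[C@H]2C(=O)[C@@H]1[C@@H](c1ccc(OCc3ccccc3)c(OCc3ccccc3)c1)[C@@H]2c1cc(OCc3ccccc3)cc(OCc3ccccc3)c1 | intermediate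
13 | (1R,5S,6S,7S)-7-(3,4-dihydroxyphenyl)-6-(3,5-dihydroxyphenyl)-4-[(E)-2-(3,4-dihydroxyphenyl)ethenyl]bicyclo[3.2.1]oct-3-ene-2,8-dione | O=C1C=C(/C=C/c2ccc(O)c(O)c2)[C@H]2C(=O)[C@@H]1[C@@H](c1ccc(O)c(O)c1)[C@@H]2c1cc(O)cc(O)c1 | target

Total step count: 8. Longest linear sequence: 7 steps (steps 1, 3, 4, 5, 6, 7, 8).

Steps most likely to fail

Step 4 (key step). The ion pair may simply return to the cyclobutane, or lose the C5 proton, aromatise and close through oxygen to a dihydrobenzofuranol; on warming, TiCl4 may also start to cleave benzyl ethers. The fallback sets out from 2 and 4 and comes back at 8. It changes the group that is lost in the irreversible event: alkoxy exchange at the vinylogous ester of 2 with benzyl alcohol (cat. TsOH, benzene, removal of methanol) would give 2-(benzyloxy)-6-methylcyclohexa-2,5-diene-1,4-dione F1. Its [2+2] addition to 4 under the conditions of step 3 would give the 3-benzyloxy analogue of cyclobutane 5 F2. The bridged O-benzyl oxocarbenium formed from F2 loses benzyl chloride far more readily than 7 loses chloromethane, so TiCl4 at −78 °C should trap the ring-expanded skeleton before any proton transfer and give 8.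

Step 3. The hindered 1,2-diaryl alkene may add only slowly to the bulky chiral titanium chelate, facial discrimination may be poor, or the ion pair may collapse directly to bridged or benzofuran products. The fallback sets out from 2 and 4 and comes back at 5. The achiral and more Lewis-acidic promoter made from TiCl4 and Ti(OiPr)4 (CH2Cl2, −78 °C), the standard system for this cycloaddition, would give the racemic cyclobutane. The enantiomers would then be separated by preparative chromatography on a chiral stationary phase, and the mirror-image cyclobutane ent-5 F3 set aside.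

Step 7. The amine may open the non-enolisable bridgehead 1,3-diketone by retro-Claisen attack, or dienamine formation at the hindered C2 carbonyl may be too slow for condensation to compete with decomposition. The fallback sets out from 10 and comes back at 12, and inverts the polarity of the coupling. Riley oxidation of the C4 methyl group (SeO2, dioxane, 80 °C) would give the 4-formyl analogue of 10 F4. Horner–Wadsworth–Emmons olefination of F4 with the sodium salt (NaH, THF, 0 °C) of diethyl [3,4-bis(benzyloxy)benzyl]phosphonate F5 would give 12 with E geometry. F5 would itself be made by Arbuzov reaction of commercial 1,2-bis(benzyloxy)-4-(chloromethyl)benzene with triethyl phosphite.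

Further compounds
F1 | step 4 | 2-(benzyloxy)-6-methylcyclohexa-2,5-diene-1,4-dione | O=C1C=C(C)C(=O)C(OCc2ccccc2)=C1
F2 | step 4 | (1R,6S,7S,8R)-3-(benzyloxy)-8-[3,4-bis(benzyloxy)phenyl]-7-[3,5-bis(benzyloxy)phenyl]-1-methylbicyclo[4.2.0]oct-3-ene-2,5-dione | C(c1ccccc1)OC1=CC(=O)[C@H]2[C@@H](c3cc(OCc4ccccc4)cc(OCc4ccccc4)c3)[C@H](c3ccc(OCc4ccccc4)c(OCc4ccccc4)c3)[C@@]2(C)C1=O
F3 | step 3 | ent-5, (1S,6R,7R,8S)-8-[3,4-bis(benzyloxy)phenyl]-7-[3,5-bis(benzyloxy)phenyl]-3-methoxy-1-methylbicyclo[4.2.0]oct-3-ene-2,5-dione | COC1=CC(=O)[C@@H]2[C@H](c3cc(OCc4ccccc4)cc(OCc4ccccc4)c3)[C@@H](c3ccc(OCc4ccccc4)c(OCc4ccccc4)c3)[C@]2(C)C1=O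
F4 | step 7 | 4-formyl analogue of 10 (CHO in place of the C4 methyl group, configuration unchanged) | O=C1C=C(C=O)[C@H]2C(=O)[C@@H]1[C@@H](c1ccc(OCc3ccccc3)c(OCc3ccccc3)c1)[C@@H]2c1cc(OCc3ccccc3)cc(OCc3ccccc3)c1
F5 | step 7 | diethyl [3,4-bis(benzyloxy)benzyl]phosphonate | CCOP(=O)(Cc1ccc(OCc2ccccc2)c(OCc2ccccc2)c1)OCC
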